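**Plan**
- **Cuts.** Pyranone A is opened at O1–C2 and C3=C4, giving a methyl salicylate and Ph3P=C=C=O. The benzene ring of unit A is then lowered to a cyclohexane-1,3-dione and cut at C4a–C5 and C8–C8a, leaving dimethyl malonate and an α-aryl enone. Pyranone B is cut in the same way as pyranone A.
- **Enabling feature.** The carbocycle of unit A (the coumarin joined through C6) is an orsellinate: ester-level C4 on C4a, oxygen on C8a and C7, CH3 on C5, aryl on C6. A malonate supplies C4, C4a and C8a, and a 3-arylpent-3-en-2-one supplies C5 with its methyl, C6, C7 and C8.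
- **Biaryl bond.** The hindered C6–C8' bond is never made by coupling. It begins as the aryl–CH2 bond set by an aromatic Claisen rearrangement at C8' of unit B.
- **Ring order.** Benzene ring B is bought as methyl orsellinate. Pyranone B closes in step 4, the carbocycle of unit A in step 8 (aromatic from step 9), and pyranone A in step 11.
- **Stereochemistry.** The target has no stereocentre and its axis is undefined, so the racemate is made. The sp3 centres of steps 6 and 8 and the enone geometry are uncontrolled, and none of them outlasts step 9, where the axis appears.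

Key step: step 8

Assumption: the SMILES carries no axial descriptor, so the racemic biaryl is the goal; methyl orsellinate and Ph3P=C=C=O are taken as purchasable.

Step 1
Reactants: 1 methyl 2,4-dihydroxy-6-methylbenzoate (methyl orsellinate); 2 allyl bromide
Product: 3 methyl 2-hydroxy-6-methyl-4-(prop-2-en-1-yloxy)benzoate
Conditions: K2CO3 (1.1 equiv), 2 (1.05 equiv), acetone, reflux
Reagents that add atoms: none
Why: Williamson ether synthesis: the 2-OH is locked in a hydrogen bond to the ester carbonyl, so about one equivalent of 2 should alkylate only the free and more acidic 4-OH, as is usual for orsellinates.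

Step 2
Reactants: 3 methyl 2-hydroxy-6-methyl-4-(prop-2-en-1-yloxy)benzoate
Product: 4 methyl 2,4-dihydroxy-6-methyl-3-(prop-2-en-1-yl)benzoate
Conditions: N,N-diethylaniline, 200 °C, argon
Reagents that add atoms: none
Why: Aromatic Claisen rearrangement: of the two free ortho positions the [3,3] shift should choose C3, between the two oxygens, because the chelated 2-hydroxy ester fixes more double-bond character in C3–C4, the pattern known for 4-allyloxy-2-hydroxyaryl carbonyl compounds, and this carbon becomes C8'.

Step 3
Reactants: 4 methyl 2,4-dihydroxy-6-methyl-3-(prop-2-en-1-yl)benzoate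
Product: 5 methyl 2-hydroxy-4-methoxy-6-methyl-3-(prop-2-en-1-yl)benzoate
Conditions: MeI (1.1 equiv), K2CO3, acetone, reflux
Reagents that add atoms: iodomethane, CI
Why: Williamson O-methylation under the same chelation control as step 1: the 4-OH reacts and the hydrogen-bonded 2-OH is kept for the ring closure.

Step 4
Reactants: 5 methyl 2-hydroxy-4-methoxy-6-methyl-3-(prop-2-en-1-yl)benzoate; 6 (triphenylphosphoranylidene)ketene (Bestmann ylide)
Product: 8 4,7-dimethoxy-5-methyl-8-(prop-2-en-1-yl)-2H-chromen-2-one, via acyl ylide 7 (not isolated)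
Conditions: 6 (1.2 equiv), toluene, reflux
Reagents that add atoms: none
Why: Bestmann ylide annulation: the phenol adds to the cumulated ylide 6 to give the stabilised ester ylide 7, and its intramolecular Wittig olefination of the adjacent ester carbonyl closes the 4-methoxy-2-pyranone in one operation, a known conversion of methyl salicylates into 4-methoxycoumarins.

Step 5
Reactants: 8 4,7-dimethoxy-5-methyl-8-(prop-2-en-1-yl)-2H-chromen-2-one
Product: 9 4,7-dimethoxy-5-methyl-8-(2-oxopropyl)-2H-chromen-2-one
Conditions: PdCl2 (10 mol %), CuCl (co-catalyst), O2 (1 atm), DMF–H2O, rt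
Reagents that add atoms: water, O
Why: Tsuji–Wacker oxidation: divalent palladium activates the terminal alkene for Markovnikov attack of water, the methyl ketone is released and CuCl/O2 returns zerovalent palladium to the divalent state, while the trisubstituted, electron-poor C3'=C4' bond of the pyranone does not take part.

Step 6
Reactants: 9 4,7-dimethoxy-5-methyl-8-(2-oxopropyl)-2H-chromen-2-one; 10 acetaldehyde
Product: 11 8-(4-hydroxy-2-oxopentan-3-yl)-4,7-dimethoxy-5-methyl-2H-chromen-2-one (diastereomer mixture)
Conditions: TiCl4 (2.2 equiv), i-Pr2NEt (1.2 equiv), CH2Cl2, −78 °C; then 10 (3 equiv), −78 °C; aq NH4Cl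
Reagents that add atoms: none
Why: Titanium-mediated soft-enolisation aldol addition: the benzylic CH2 is the more acidic α position, so amine deprotonation of the TiCl4-bound ketone should give the aryl-substituted enolate (the second equivalent of TiCl4 saturates the Lewis-basic pyranone carbonyl), which adds to acetaldehyde at low temperature with no free base left for aldehyde self-condensation, and the two new stereocentres are left uncontrolled because step 7 removes them.

Step 7
Reactants: 11 8-(4-hydroxy-2-oxopentan-3-yl)-4,7-dimethoxy-5-methyl-2H-chromen-2-one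
Product: 13 (E)-3-(4,7-dimethoxy-5-methyl-2-oxo-2H-chromen-8-yl)pent-3-en-2-one, via mesylate 12 (not isolated)
Conditions: MsCl, Et3N, CH2Cl2, 0 °C; then DBU, rt
Reagents that add atoms: none
Why: Mesylation followed by E1cB elimination through the acidic benzylic α-hydrogen gives the conjugated enone, expected mainly as the E isomer with the β-methyl group trans to acetyl, although either geometry serves equally in step 8.

Step 8
Reactants: 13 (E)-3-(4,7-dimethoxy-5-methyl-2-oxo-2H-chromen-8-yl)pent-3-en-2-one; 14 dimethyl malonate
Product: 16 methyl 5-(4,7-dimethoxy-5-methyl-2-oxo-2H-chromen-8-yl)-6-methyl-2,4-dioxocyclohexane-1-carboxylate (diastereomer mixture, largely enolised), via Michael adduct 15 (not isolated)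
Conditions: NaOMe (1.0 equiv), 14 (1.3 equiv), dry MeOH, reflux; then cold 1 M HCl
Reagents that add atoms: none
Why: The sodium enolate of 14 adds to the β carbon of 13 (bond C4a–C5), methanol protonates the aryl-stabilised enolate to give 15, and the small equilibrium share of the methyl-ketone enolate then attacks one of the two ester groups and expels methoxide (bond C8–C8a). This is the classical Michael–Claisen (dimedone-type) annulation of malonates with enones, which is also known for α-aryl and α-alkyl β-substituted enones. The one ring closes in the 6-(enolendo)-exo-trig mode, and deprotonation of the acidic 1,3-dione by the released methoxide pulls both reversible steps forward. C1, C5 and C6 of the new ring become stereocentres with no controlling element; C1 and C5 can epimerise toward the all-equatorial isomer, and all three are erased in step 9. The step needs conjugate addition ahead of carbonyl addition and a single acylation mode: the soft, reversibly adding malonate anion secures the first, and the second follows because the competing benzylic enolate could close only a four-membered ring. Lactone B should survive because base is limited to the one equivalent that ends up bound as the dione enolate, methoxide exchange at C4' is degenerate, and methanolysis at C2' is reversible and undone on acidification, 4-methoxycoumarins being themselves preparable in methanolic NaOMe.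

Step 9
Reactants: 16 methyl 5-(4,7-dimethoxy-5-methyl-2-oxo-2H-chromen-8-yl)-6-methyl-2,4-dioxocyclohexane-1-carboxylate
Product: 18 methyl 3-(4,7-dimethoxy-5-methyl-2-oxo-2H-chromen-8-yl)-4,6-dihydroxy-2-methylbenzoate (racemic axis), via 3-iodo dione 17 (not isolated)
Conditions: I2 (20 mol %), DMSO, 80 °C
Reagents that add atoms: none
Why: Iodine-catalysed oxidative aromatisation, a known way from malonate–enone adducts to resorcylates: the enolised 1,3-dione is iodinated far faster than the deactivated coumarin ring, vinylogous loss of HI and tautomerisation give the resorcinol, and DMSO reoxidises HI to I2 so that neither a strong electrophile nor strong acid builds up.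

Step 10
Reactants: 18 methyl 3-(4,7-dimethoxy-5-methyl-2-oxo-2H-chromen-8-yl)-4,6-dihydroxy-2-methylbenzoate
Product: 19 methyl 3-(4,7-dimethoxy-5-methyl-2-oxo-2H-chromen-8-yl)-6-hydroxy-4-methoxy-2-methylbenzoate
Conditions: MeI (1.1 equiv), K2CO3, acetone, reflux
Reagents that add atoms: iodomethane, CI
Why: Williamson O-methylation: the 4-OH next to the biaryl bond (future C7–OH) is free whereas the 6-OH is chelated to the ester, so the discrimination used in steps 1 and 3 should hold despite the neighbouring aryl group, and K2CO3 in acetone leaves lactone B untouched.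

Step 11
Reactants: 19 methyl 3-(4,7-dimethoxy-5-methyl-2-oxo-2H-chromen-8-yl)-6-hydroxy-4-methoxy-2-methylbenzoate; 6 (triphenylphosphoranylidene)ketene
Product: 21 4,4',7,7'-tetramethoxy-5,5'-dimethyl-2H,2'H-[6,8'-bichromene]-2,2'-dione (target, racemic), via acyl ylide 20 (not isolated)
Conditions: 6 (1.3 equiv), toluene, reflux
Reagents that add atoms: none
Why: Bestmann ylide annulation as rehearsed in step 4: O–H addition gives ylide 20, and the intramolecular Wittig reaction on the ester, which the flanking methyl group twists out of the ring plane and so exposes to the in-plane ylide carbon, closes pyranone A with the C4 methoxy group already in place, while lactone B is inert to a stabilised ylide.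

**Compound list**
1 | methyl 2,4-dihydroxy-6-methylbenzoate (methyl orsellinate) | COC(=O)c1c(C)cc(O)cc1O | starting material
2 | allyl bromide | C=CCBr | starting material
3 | methyl 2-hydroxy-6-methyl-4-(prop-2-en-1-yloxy)benzoate | COC(=O)c1c(C)cc(OCC=C)cc1O | intermediate
4 | methyl 2,4-dihydroxy-6-methyl-3-(prop-2-en-1-yl)benzoate | COC(=O)c1c(C)cc(O)c(CC=C)c1O | intermediate
5 | methyl 2-hydroxy-4-methoxy-6-methyl-3-(prop-2-en-1-yl)benzoate | COC(=O)c1c(C)cc(OC)c(CC=C)c1O | intermediate
6 | (triphenylphosphoranylidene)ketene | O=C=C=P(c1ccccc1)(c1ccccc1)c1ccccc1 | starting material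
7 | methyl 4-methoxy-6-methyl-3-(prop-2-en-1-yl)-2-[(triphenylphosphoranylidene)acetoxy]benzoate (not isolated) | COC(=O)c1c(C)cc(OC)c(CC=C)c1OC(=O)C=P(c1ccccc1)(c1ccccc1)c1ccccc1 | intermediate
8 | 4,7-dimethoxy-5-methyl-8-(prop-2-en-1-yl)-2H-chromen-2-one | C=CCc1c(OC)cc(C)c2c(OC)cc(=O)oc12 | intermediate
9 | 4,7-dimethoxy-5-methyl-8-(2-oxopropyl)-2H-chromen-2-one | CC(=O)Cc1c(OC)cc(C)c2c(OC)cc(=O)oc12 | intermediate
10 | acetaldehyde | CC=O | starting material
11 | 8-(4-hydroxy-2-oxopentan-3-yl)-4,7-dimethoxy-5-methyl-2H-chromen-2-one (diastereomer mixture) | CC(O)C(C(C)=O)c1c(OC)cc(C)c2c(OC)cc(=O)oc12 | intermediate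
12 | 3-(4,7-dimethoxy-5-methyl-2-oxo-2H-chromen-8-yl)-4-oxopentan-2-yl methanesulfonate (not isolated) | CC(OS(C)(=O)=O)C(C(C)=O)c1c(OC)cc(C)c2c(OC)cc(=O)oc12 | intermediate
13 | (E)-3-(4,7-dimethoxy-5-methyl-2-oxo-2H-chromen-8-yl)pent-3-en-2-one | C/C=C(\c1c(OC)cc(C)c2c(OC)cc(=O)oc12)C(C)=O | intermediate
14 | dimethyl malonate | COC(=O)CC(=O)OC | starting material
15 | dimethyl 2-[3-(4,7-dimethoxy-5-methyl-2-oxo-2H-chromen-8-yl)-4-oxopentan-2-yl]propanedioate (diastereomer mixture, not isolated) | COC(=O)C(C(=O)OC)C(C)C(C(C)=O)c1c(OC)cc(C)c2c(OC)cc(=O)oc12 | intermediate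
16 | methyl 5-(4,7-dimethoxy-5-methyl-2-oxo-2H-chromen-8-yl)-6-methyl-2,4-dioxocyclohexane-1-carboxylate (diastereomer mixture) | COC(=O)C1C(C)C(c2c(OC)cc(C)c3c(OC)cc(=O)oc23)C(=O)CC1=O | intermediate
17 | methyl 5-(4,7-dimethoxy-5-methyl-2-oxo-2H-chromen-8-yl)-3-iodo-6-methyl-2,4-dioxocyclohexane-1-carboxylate (not isolated) | COC(=O)C1C(C)C(c2c(OC)cc(C)c3c(OC)cc(=O)oc23)C(=O)C(I)C1=O | intermediate
18 | methyl 3-(4,7-dimethoxy-5-methyl-2-oxo-2H-chromen-8-yl)-4,6-dihydroxy-2-methylbenzoate (racemic axis) | COC(=O)c1c(O)cc(O)c(-c2c(OC)cc(C)c3c(OC)cc(=O)oc23)c1C | intermediate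
19 | methyl 3-(4,7-dimethoxy-5-methyl-2-oxo-2H-chromen-8-yl)-6-hydroxy-4-methoxy-2-methylbenzoate (racemic axis) | COC(=O)c1c(O)cc(OC)c(-c2c(OC)cc(C)c3c(OC)cc(=O)oc23)c1C | intermediate
20 | methyl 3-(4,7-dimethoxy-5-methyl-2-oxo-2H-chromen-8-yl)-4-methoxy-2-methyl-6-[(triphenylphosphoranylidene)acetoxy]benzoate (not isolated) | COC(=O)c1c(OC(=O)C=P(c2ccccc2)(c2ccccc2)c2ccccc2)cc(OC)c(-c2c(OC)cc(C)c3c(OC)cc(=O)oc23)c1C | intermediate
21 | 4,4',7,7'-tetramethoxy-5,5'-dimethyl-2H,2'H-[6,8'-bichromene]-2,2'-dione (racemic axis) | COc1cc2oc(=O)cc(OC)c2c(C)c1-c1c(OC)cc(C)c2c(OC)cc(=O)oc12 | target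

Total step count: 11. Longest linear sequence: 11 steps, from 1 to 21.

**Steps most likely to fail**

**Step 8.**
- Risk: conjugate addition to the α-aryl, β-methyl acceptor may be slow and reversible, and long heating with methoxide may methanolyse lactone B.
- Fallback: this sets out from 13 and 14 and separates the two bond formations under different activation.
- Compound 14 is silylated (Me3SiOTf, Et3N, CH2Cl2) to the ketene silyl acetal methyl 3-methoxy-3-(trimethylsilyloxy)prop-2-enoate F1.
- F1 is added to 13 in a Lewis-acid Mukaiyama–Michael reaction (TiCl4, CH2Cl2, −78 °C). This traps the adduct irreversibly and contains no alkoxide.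
- Aqueous work-up gives 15, now isolated. A short treatment with the hindered base KOt-Bu (1.1 equiv) in t-BuOH–THF performs the Claisen closure, and the route is rejoined at 16.

**Step 6.**
- Risk: the twisted, di-ortho-substituted aryl group conjugates poorly, so enolisation may drift to the methyl side, and acetaldehyde may self-condense.
- Fallback: this sets out from 9 and fixes the regiochemistry in an isolable nucleophile.
- Equilibrating silylation (Me3SiCl, NaI, Et3N, MeCN) gives the more substituted enol ether (Z)-4,7-dimethoxy-5-methyl-8-[2-(trimethylsilyloxy)prop-1-en-1-yl]-2H-chromen-2-one F2.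
- F2 is combined with acetaldehyde dimethyl acetal in a Mukaiyama aldol-type reaction (catalytic Me3SiOTf, CH2Cl2, −78 °C). This gives the β-methoxy ketone 4,7-dimethoxy-8-(4-methoxy-2-oxopentan-3-yl)-5-methyl-2H-chromen-2-one F3.
- DBU then eliminates methanol, so steps 6 and 7 are both replaced and the route is rejoined at 13.

**Step 9.**
- Risk: iodination of the newly formed resorcinol ring may drain the catalyst, the reaction may stall at the halogenated dione stage, or acid may remove the 4'-O-methyl group.
- Fallback: this sets out from 16 and uses no halogen.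
- Double silylation (Me3SiOTf, Et3N, CH2Cl2) gives the cyclohexa-1,3-diene methyl 5-(4,7-dimethoxy-5-methyl-2-oxo-2H-chromen-8-yl)-6-methyl-2,4-bis(trimethylsilyloxy)cyclohexa-1,3-diene-1-carboxylate F4.
- DDQ (toluene, rt) dehydrogenates F4 by hydride abstraction to the aryl silyl ether methyl 3-(4,7-dimethoxy-5-methyl-2-oxo-2H-chromen-8-yl)-2-methyl-4,6-bis(trimethylsilyloxy)benzoate F5.
- Dilute HCl in MeOH removes the silyl groups, and the route is rejoined at 18.

**Further compounds**
F1 | step 8 | methyl 3-methoxy-3-(trimethylsilyloxy)prop-2-enoate (E/Z mixture) | COC(=O)C=C(OC)O[Si](C)(C)C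
F2 | step 6 | (Z)-4,7-dimethoxy-5-methyl-8-[2-(trimethylsilyloxy)prop-1-en-1-yl]-2H-chromen-2-one | C/C(O[Si](C)(C)C)=C/c1c(OC)cc(C)c2c(OC)cc(=O)oc12
F3 | step 6 | 4,7-dimethoxy-8-(4-methoxy-2-oxopentan-3-yl)-5-methyl-2H-chromen-2-one (diastereomer mixture) | COC(C)C(C(C)=O)c1c(OC)cc(C)c2c(OC)cc(=O)oc12
F4 | step 9 | methyl 5-(4,7-dimethoxy-5-methyl-2-oxo-2H-chromen-8-yl)-6-methyl-2,4-bis(trimethylsilyloxy)cyclohexa-1,3-diene-1-carboxylate (diastereomer mixture) | COC(=O)C1=C(O[Si](C)(C)C)C=C(O[Si](C)(C)C)C(c2c(OC)cc(C)c3c(OC)cc(=O)oc23)C1C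
F5 | step 9 | methyl 3-(4,7-dimethoxy-5-methyl-2-oxo-2H-chromen-8-yl)-2-methyl-4,6-bis(trimethylsilyloxy)benzoate | COC(=O)c1c(O[Si](C)(C)C)cc(O[Si](C)(C)C)c(-c2c(OC)cc(C)c3c(OC)cc(=O)oc23)c1C
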